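The constants are invented; the flask was simulated.

Starting material takes up dissolved gas once to give the target, and the same gas can strike the target a second time.

starting material 0.050 M; gas phase 7.2 mM (held); time 6.0 d

- amount of target and crystals together at 6.0 d, in percent of the starting material charged
- concentration of dissolved gas in solution at 3.0 d, in percent of saturation
- the change that raises the amount of target and crystals together at 6.0 d, in percent of the starting material charged most ("none" if none brings more than 2 percentage points) (ochre / teal / red / green / none)
- amount of target and crystals together at 6.0 d, in percent of the starting material charged, after red

- ochre: doubling the dissolution coefficient of step 6, all else as stated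
- teal: doubling the saturation concentration of gas phase, all else as stated
- red: doubling the transfer coefficient of step 1, all else as stated
- green: doubling the solubility in step 6, all else as stated

- amounts and yields of target count crystals too
- two of one species on the left: rate k times its square, two consumed each time
- given per volume of solution although it is solid: crystals
- at the start none of the gas is dissolved
- run time (flask): 6.0 d

    gas phase ⇌ dissolved gas, rate k1*(csat - [dissolved gas]) (k1 = 0.377 h⁻¹, csat = 7.2 mM)
    starting material + dissolved gas → target (k2 = 86.8 M⁻¹ h⁻¹)
    dissolved gas + target → over-reacted product (k3 = 8.54 M⁻¹ h⁻¹)
    dissolved gas ⇌ dormant form (K4 = 3.2, k4 = 0.0426 h⁻¹)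
    2 dissolved gas → self-condensation product (k5 = 6.46 M⁻¹ h⁻¹)
    crystals ⇌ target, rate k6*(cs6 - [target]) while solid is left; crystals form when [target] > cs6 (cs6 = 0.81 mM, k6 = 6.24 h⁻¹)

The reckoning here follows one target molecule and adds one process at a time. In the main step, the gas phase feeds at most 2.71 mM h⁻¹, so the charge needs at least 18.4 h, less than the 6.0 d allowed. Against starting material as charged, dissolved gas has a half-life of 0.16 h, shorter than the 0.68 d of the forward step to the dormant form, so this first picture sends the gas into the main step.

Over-reaction comes next. At saturation, a dissolved target molecule is struck at a pseudo-first-order 0.0615 h⁻¹, and the table carries that rate through for a target kept fully dissolved. Crystals change the fork: a molecule in a crystal is out of reach, and solution holds 0.81 mM, or 1.62% of the charge. While solid is left, the loss is therefore the drain, the rate constant of over-reaction times the solubility times the dissolved gas, whatever the amount of crystals.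

Self-condensation then holds the gas down. Setting transfer equal to that loss gives 5.98 mM, or 83.0% of saturation, before the dormant form draws more. The drain becomes 0.0413 mM h⁻¹.

| In the flask | Target and crystals at the end |
|---|---|
| Main step | 100% |
| Plus over-reaction, no crystals | 0.0443% |
| Plus crystals, gas saturated | 87.5% |
| Plus self-condensation | 89.6% |

With red, the fill time halves and the gas rises to 6.48 mM, giving 87.9%. Green and teal raise the drain, and ochre does not enter it, so this reckoning answers none.

The forecast gives a yield of 90%, a dissolved gas at 80% of saturation at 3.0 d, none as the best change, and 88.4% after red. Its saturation lies below the reckoned figure, its red yield above the reckoned one, and its grounds are: “None of the changes helps because faster transfer, more gas or higher solubility all speed over-reaction once the starting material is gone”.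

The simulation gives a yield of 90.1%, a dissolved gas at 78.7% of saturation at 3.0 d, none as the best change, and 88.1% after red. The changes bring 0.058 percentage points for ochre, −9 points for teal, −2 points for red and −9.4 points for green. The simulated yield moves by 5 points at a run time of 3.36 d below the present one or 8.61 d above it, so the forecast's 90% belongs to the 6.0 d asked.

The flask keeps 90.1% because target dissolves up to 0.81 mM and the time allowed is 6.0 d: without the solubility limit the run ends at 0.573%, and at ten times the time 0% remains. From 3.0 d to 6.0 d, the drain at the 0.00566 M of dissolved gas present at 3.00 d comes to 5.64% of the charge, and over-reacted product rises by 5.7 points. For the neighbour flask with 0.085 M of starting material, the drain gives 5.47% of its charge, and that flask ends with 5.23% over-reacted product.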